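The five-membered ring is left open until late. In daucane numbering C4, at carbonyl level, is bonded to C5, and C5 is β to a C10 ketone whose α-carbon is the quaternary ring-fusion atom C1. The C1=C5 bond of a seven-membered cross-conjugated dienone can therefore take an acetyl anion equivalent (C4–C3) at C5 and, via the enolate, formaldehyde (C2) at C1. One flask forms C4–C5 and C1–C2 and relays the C6 silyloxy stereocentre to C5 and C1, trans to each other as the trans ring fusion requires. The precursor, (S)-4-silyloxy-2,6-dimethylcyclohepta-2,6-dienone, is made from (S)-epichlorohydrin by ring-closing metathesis.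

Key step: step 9

Remark: the carbocycle is numbered as in daucane throughout (C1 ring-fusion carbon bearing methyl C15; C2, C3, C4 in the five-membered ring, isopropyl on C4; C5 ring-fusion CH; C6, C7, C8 bearing methyl C14, C9, C10 in the seven-membered ring). All numbered starting materials are taken to be commercial, formaldehyde as paraformaldehyde.

Step 1
Reactants: 1 (S)-epichlorohydrin; 2 ethynyltrimethylsilane
Product: 4 (S)-1-chloro-5-(trimethylsilyl)pent-4-yn-2-ol, via lithium (trimethylsilyl)acetylide 3 (not isolated)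
Conditions: 2, n-BuLi, THF, −78 °C; BF3·OEt2; then 1, −78 °C; aq. NH4Cl
Reagents that add atoms: none
Why: Yamaguchi–Hirao alkynylation, in which the BF3-activated epoxide is opened by the acetylide at its unsubstituted carbon, so the stereocentre is not touched and the primary chloride survives at −78 °C.

Step 2
Reactants: 4 (S)-1-chloro-5-(trimethylsilyl)pent-4-yn-2-ol
Product: 7 (S)-hex-1-en-5-yn-3-ol, via epoxide 5 (not isolated), via silylated enynol 6 (not isolated)
Conditions: Me3S+ I− (4 equiv), n-BuLi (4 equiv), THF, −10 °C → rt; then MeOH, K2CO3, rt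
Reagents that add atoms: trimethylsulfonium iodide, C[S+](C)C.[I-]
Why: Base closes the chlorohydrin to the terminal epoxide (Williamson), dimethylsulfonium methylide opens it at the CH2 terminus and the betaine loses dimethyl sulfide to give the allylic alcohol (one-carbon epoxide homologation), and methoxide then cleaves the alkynyl C–Si bond; the C–O bond at the stereocentre is never broken.

Step 3
Reactants: 7 (S)-hex-1-en-5-yn-3-ol
Product: 8 (S)-tert-butyl(hex-1-en-5-yn-3-yloxy)dimethylsilane
Conditions: TBSCl, imidazole, DMF, 0 °C → rt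
Reagents that add atoms: tert-butyldimethylsilyl chloride, CC(C)(C)[Si](C)(C)Cl
Why: Imidazole-mediated silylation of a secondary alcohol, which also makes the volatile enynol easy to handle and installs the bulky ether that later directs the cuprate.

Step 4
Reactants: 8 (S)-tert-butyl(hex-1-en-5-yn-3-yloxy)dimethylsilane
Product: 10 methyl (S)-5-[(tert-butyldimethylsilyl)oxy]hept-6-en-2-ynoate, via lithium acetylide 9 (not isolated)
Conditions: n-BuLi, THF, −78 °C; ClCO2Me, −78 → 0 °C
Reagents that add atoms: methyl chloroformate, COC(=O)Cl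
Why: Deprotonation of the terminal alkyne and C-acylation of the acetylide by a chloroformate, a routine ynoate synthesis that supplies C10.

Step 5
Reactants: 10 methyl (S)-5-[(tert-butyldimethylsilyl)oxy]hept-6-en-2-ynoate
Product: 11 methyl (2Z,5S)-5-[(tert-butyldimethylsilyl)oxy]-3-methylhepta-2,6-dienoate
Conditions: Me2CuLi (from MeLi, CuI), THF, −78 °C; MeOH then aq. NH4Cl at −78 °C
Reagents that add atoms: lithium dimethylcuprate, [Li+].C[Cu-]C
Why: Syn conjugate addition (carbocupration) of the cuprate to the ynoate followed by cold protonation puts the new methyl C14 cis to hydrogen, so the chain and the ester end up cis (Z), the geometry the seven-membered ring needs.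

Step 6
Reactants: 11 methyl (2Z,5S)-5-[(tert-butyldimethylsilyl)oxy]-3-methylhepta-2,6-dienoate
Product: 12 (2Z,5S)-5-[(tert-butyldimethylsilyl)oxy]-N-methoxy-N,3-dimethylhepta-2,6-dienamide
Conditions: MeNH(OMe)·HCl, AlMe3, CH2Cl2, 0 °C → rt
Reagents that add atoms: N,O-dimethylhydroxylamine hydrochloride, CNOC.Cl
Why: Weinreb aminolysis of the ester by the aluminium amide, under which neither the Z alkene nor the silyl ether is at risk.

Step 7
Reactants: 12 (2Z,5S)-5-[(tert-butyldimethylsilyl)oxy]-N-methoxy-N,3-dimethylhepta-2,6-dienamide; 13 isopropenylmagnesium bromide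
Product: 14 (4Z,7S)-7-[(tert-butyldimethylsilyl)oxy]-2,5-dimethylnona-1,4,8-trien-3-one
Conditions: 13, THF, −20 → 0 °C; aq. NH4Cl
Reagents that add atoms: none
Why: Weinreb ketone synthesis, in which the chelated tetrahedral adduct stops at the ketone stage and the β,β-disubstituted enamide resists 1,4-addition; the Grignard reagent brings C1 and C15.

Step 8
Reactants: 14 (4Z,7S)-7-[(tert-butyldimethylsilyl)oxy]-2,5-dimethylnona-1,4,8-trien-3-one
Product: 15 (S)-4-[(tert-butyldimethylsilyl)oxy]-2,6-dimethylcyclohepta-2,6-dien-1-one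
Conditions: second-generation Hoveyda–Grubbs catalyst RuCl2(=CH-2-iPrOC6H4)(H2IMes) (5 mol %), toluene (5 mM), 60 °C
Reagents that add atoms: none
Why: Ring-closing olefin metathesis between the allylic-ether vinyl group and the isopropenyl ketone, helped by the Z alkene that holds the termini close, should form the trisubstituted C1=C5 bond of the seven-membered ring with loss of ethylene.

Step 9
Reactants: 15 (S)-4-[(tert-butyldimethylsilyl)oxy]-2,6-dimethylcyclohepta-2,6-dien-1-one; 16 ethyl vinyl ether; 17 formaldehyde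
Product: 21 (5S,6S,7R)-5-[(tert-butyldimethylsilyl)oxy]-6-(1-ethoxyethenyl)-7-(hydroxymethyl)-3,7-dimethylcyclohept-2-en-1-one, via 1-ethoxyvinyllithium 18 (not isolated), via lithium bis(1-ethoxyvinyl)cuprate 19 (not isolated), via lithium enolate 20 (not isolated)
Conditions: 16, t-BuLi, THF, −78 → 0 °C; CuBr·SMe2, −78 → −40 °C; 15, −78 °C; 17 (gas, cracked from paraformaldehyde), −78 °C; aq. NH4Cl/NH3
Reagents that add atoms: none
Why: The cuprate complexes the less substituted enone arm and transfers a 1-ethoxyvinyl group to C5 (1,4-addition), giving the C10 enolate 20, which then adds through C1 to monomeric formaldehyde in an aldol reaction. The closest known reaction type is the conjugate addition of α-alkoxyvinyl cuprates to cycloalkenones combined with aldehyde trapping of the enolate (three-component coupling). No ring closes; the new bonds C4–C5 and C1–C2 are the two that later frame the five-membered ring. C5 is set by the C6 silyloxy group, which the reagent avoids (anti addition), and C1 is set by the new C5 substituent, because formaldehyde approaches the enolate face opposite to it, so the single stereocentre of 15 is relayed to three contiguous ones with C2 and C4 trans. The step needs regioselectivity between the two enone arms, secured by the C14 methyl that makes C8 a disubstituted and therefore slow β-carbon, and it needs the silyloxy group to stay in place, secured by the low basicity of the cuprate at −78 °C and a buffered work-up that also spares the enol ether.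

Step 10
Reactants: 21 (5S,6S,7R)-5-[(tert-butyldimethylsilyl)oxy]-6-(1-ethoxyethenyl)-7-(hydroxymethyl)-3,7-dimethylcyclohept-2-en-1-one
Product: 22 (5S,6S,7R)-6-acetyl-5-[(tert-butyldimethylsilyl)oxy]-7-(hydroxymethyl)-3,7-dimethylcyclohept-2-en-1-one
Conditions: oxalic acid (0.2 equiv), THF/H2O (4:1), 0 °C → rt
Reagents that add atoms: water, O
Why: Acid-catalysed hydrolysis of the enol ether through its oxocarbenium ion unveils the C4 methyl ketone (possibly in equilibrium with its cyclic hemiketal), and the weak acid leaves the secondary silyl ether intact.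

Step 11
Reactants: 22 (5S,6S,7R)-6-acetyl-5-[(tert-butyldimethylsilyl)oxy]-7-(hydroxymethyl)-3,7-dimethylcyclohept-2-en-1-one
Product: 23 (1R,6S,7S)-7-acetyl-6-[(tert-butyldimethylsilyl)oxy]-1,4-dimethyl-2-oxocyclohept-3-ene-1-carbaldehyde
Conditions: Dess–Martin periodinane, CH2Cl2, 0 °C → rt
Reagents that add atoms: none
Why: Dess–Martin oxidation of the neopentyl primary alcohol gives the C2 aldehyde under non-basic conditions, and the quaternary C1 cannot epimerise.

Step 12
Reactants: 23 (1R,6S,7S)-7-acetyl-6-[(tert-butyldimethylsilyl)oxy]-1,4-dimethyl-2-oxocyclohept-3-ene-1-carbaldehyde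
Product: 25 (1R,2S,5S,6S)-6-[(tert-butyldimethylsilyl)oxy]-2-hydroxy-11,12,13-trinordauc-8-ene-4,10-dione, via lithium enolate 24 (not isolated)
Conditions: LiN(SiMe3)2 (1.1 equiv), THF, −78 °C; AcOH, −78 °C
Reagents that add atoms: none
Why: The kinetic enolate of the methyl ketone adds to the neighbouring non-enolisable aldehyde in a 5-exo-trig intramolecular aldol reaction that forms C2–C3 and the trans-fused five-membered ring, and lithium chelation of the aldehyde and C10 carbonyl oxygens should place the new C2 hydroxyl on the side of C10, anti to C15.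

Step 13
Reactants: 25 (1R,2S,5S,6S)-6-[(tert-butyldimethylsilyl)oxy]-2-hydroxy-11,12,13-trinordauc-8-ene-4,10-dione; 26 isopropylmagnesium chloride
Product: 27 (1R,2S,4R,5S,6S)-6-[(tert-butyldimethylsilyl)oxy]-2,4-dihydroxydauc-8-en-10-one
Conditions: LaCl3·2LiCl (1.1 equiv), THF, 0 °C; 26 (3 equiv), −40 → 0 °C; aq. NH4Cl
Reagents that add atoms: none
Why: Lanthanum-salt-promoted Grignard 1,2-addition suppresses enolisation and β-hydride reduction, the more accessible cyclopentanone should react before the neopentyl, conjugated C10 ketone, and the reagent should enter anti to the angular methyl C15 so that the C4 hydroxyl is cis to C15.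

Step 14
Reactants: 27 (1R,2S,4R,5S,6S)-6-[(tert-butyldimethylsilyl)oxy]-2,4-dihydroxydauc-8-en-10-one
Product: 28 (1R,2S,4R,5S,6S)-2-acetoxy-6-[(tert-butyldimethylsilyl)oxy]-4-hydroxydauc-8-en-10-one
Conditions: Ac2O, pyridine, DMAP (cat.), CH2Cl2, 0 °C → rt
Reagents that add atoms: acetic anhydride, CC(=O)OC(C)=O
Why: DMAP-catalysed acetylation distinguishes the secondary C2 hydroxyl from the hindered tertiary C4 hydroxyl and removes the retro-aldol liability of the free C2 alcohol.

Step 15
Reactants: 28 (1R,2S,4R,5S,6S)-2-acetoxy-6-[(tert-butyldimethylsilyl)oxy]-4-hydroxydauc-8-en-10-one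
Product: 29 (1S,2S,4R,5S,6S,10S)-2-acetoxy-6-[(tert-butyldimethylsilyl)oxy]dauc-8-ene-4,10-diol
Conditions: NaBH4, CeCl3·7H2O, MeOH, −78 → −40 °C
Reagents that add atoms: none
Why: Luche 1,2-reduction of the enone, in which hydride should approach C10 anti to the axial C15 methyl on the adjacent carbon and give the allylic alcohol cis to C15 (the C1 descriptor changes by priority only).

Step 16
Reactants: 29 (1S,2S,4R,5S,6S,10S)-2-acetoxy-6-[(tert-butyldimethylsilyl)oxy]dauc-8-ene-4,10-diol
Product: 30 (1R,2S,4R,5S,6S,10S)-2-acetoxy-10-benzoyloxy-6-[(tert-butyldimethylsilyl)oxy]dauc-8-en-4-ol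
Conditions: BzCl, DMAP, pyridine, CH2Cl2, rt
Reagents that add atoms: benzoyl chloride, O=C(Cl)c1ccccc1
Why: DMAP-catalysed benzoylation of the only free secondary hydroxyl, while the tertiary C4 hydroxyl is too hindered to react.

Step 17
Reactants: 30 (1R,2S,4R,5S,6S,10S)-2-acetoxy-10-benzoyloxy-6-[(tert-butyldimethylsilyl)oxy]dauc-8-en-4-ol
Product: 31 (1R,2S,4R,5S,6S,10S)-2-acetoxy-10-benzoyloxydauc-8-ene-4,6-diol
Conditions: HF·pyridine, pyridine, THF, 0 °C → rt
Reagents that add atoms: none
Why: Fluoride cleavage of the silyl ether under buffered, weakly acidic conditions that do not hydrolyse or shift the acetate and the allylic benzoate.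

Step 18
Reactants: 31 (1R,2S,4R,5S,6S,10S)-2-acetoxy-10-benzoyloxydauc-8-ene-4,6-diol; 32 angelic acid
Product: 34 (1R,2S,4R,5S,6S,10S)-2-acetoxy-6-angeloyloxy-10-benzoyloxydauc-8-en-4-ol, via mixed anhydride 33 (not isolated)
Conditions: 32, 2,4,6-trichlorobenzoyl chloride, Et3N, toluene, rt; then 31, 80 °C
Reagents that add atoms: none
Why: Yamaguchi-type esterification through the mixed anhydride without DMAP, the variant that transfers the angeloyl group without Z-to-E isomerisation, acylates only the secondary C6 hydroxyl.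

Compound list
1 | (S)-epichlorohydrin, (S)-2-(chloromethyl)oxirane | ClC[C@@H]1CO1 | starting material
2 | ethynyltrimethylsilane | C#C[Si](C)(C)C | starting material
3 | lithium (trimethylsilyl)acetylide | [Li]C#C[Si](C)(C)C | intermediate
4 | (S)-1-chloro-5-(trimethylsilyl)pent-4-yn-2-ol | ClC[C@@H](O)CC#C[Si](C)(C)C | intermediate
5 | (S)-trimethyl[3-(oxiran-2-yl)prop-1-yn-1-yl]silane | C[Si](C)(C)C#CC[C@H]1CO1 | intermediate
6 | (S)-6-(trimethylsilyl)hex-1-en-5-yn-3-ol | C=C[C@@H](O)CC#C[Si](C)(C)C | intermediate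
7 | (S)-hex-1-en-5-yn-3-ol | C=C[C@@H](O)CC#C | intermediate
8 | (S)-tert-butyl(hex-1-en-5-yn-3-yloxy)dimethylsilane | C=C[C@@H](O[Si](C)(C)C(C)(C)C)CC#C | intermediate
9 | lithium acetylide of 8 | C=C[C@@H](O[Si](C)(C)C(C)(C)C)CC#C[Li] | intermediate
10 | methyl (S)-5-[(tert-butyldimethylsilyl)oxy]hept-6-en-2-ynoate | C=C[C@@H](O[Si](C)(C)C(C)(C)C)CC#CC(=O)OC | intermediate
11 | methyl (2Z,5S)-5-[(tert-butyldimethylsilyl)oxy]-3-methylhepta-2,6-dienoate | C=C[C@@H](O[Si](C)(C)C(C)(C)C)C/C(C)=C\C(=O)OC | intermediate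
12 | (2Z,5S)-5-[(tert-butyldimethylsilyl)oxy]-N-methoxy-N,3-dimethylhepta-2,6-dienamide | C=C[C@@H](O[Si](C)(C)C(C)(C)C)C/C(C)=C\C(=O)N(C)OC | intermediate
13 | isopropenylmagnesium bromide | C=C(C)[Mg]Br | starting material
14 | (4Z,7S)-7-[(tert-butyldimethylsilyl)oxy]-2,5-dimethylnona-1,4,8-trien-3-one | C=C[C@@H](O[Si](C)(C)C(C)(C)C)C/C(C)=C\C(=O)C(C)=C | intermediate
15 | (S)-4-[(tert-butyldimethylsilyl)oxy]-2,6-dimethylcyclohepta-2,6-dien-1-one (key-step precursor) | CC1=C[C@@H](O[Si](C)(C)C(C)(C)C)CC(C)=CC1=O | intermediate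
16 | ethyl vinyl ether | C=COCC | starting material
17 | formaldehyde (monomer from paraformaldehyde) | C=O | starting material
18 | 1-ethoxyvinyllithium | [Li]C(=C)OCC | intermediate
19 | lithium bis(1-ethoxyvinyl)cuprate | [Li+].C=C(OCC)[Cu-]C(=C)OCC | intermediate
20 | lithium enolate of the C5 adduct (C10–OLi, C10=C1) | C=C(OCC)[C@@H]1[C@@H](O[Si](C)(C)C(C)(C)C)CC(C)=CC(O[Li])=C1C | intermediate
21 | (5S,6S,7R)-5-[(tert-butyldimethylsilyl)oxy]-6-(1-ethoxyethenyl)-7-(hydroxymethyl)-3,7-dimethylcyclohept-2-en-1-one (key-step product) | C=C(OCC)[C@@H]1[C@@H](O[Si](C)(C)C(C)(C)C)CC(C)=CC(=O)[C@@]1(C)CO | intermediate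
22 | (5S,6S,7R)-6-acetyl-5-[(tert-butyldimethylsilyl)oxy]-7-(hydroxymethyl)-3,7-dimethylcyclohept-2-en-1-one | CC(=O)[C@@H]1[C@@H](O[Si](C)(C)C(C)(C)C)CC(C)=CC(=O)[C@@]1(C)CO | intermediate
23 | (1R,6S,7S)-7-acetyl-6-[(tert-butyldimethylsilyl)oxy]-1,4-dimethyl-2-oxocyclohept-3-ene-1-carbaldehyde | CC(=O)[C@@H]1[C@@H](O[Si](C)(C)C(C)(C)C)CC(C)=CC(=O)[C@@]1(C)C=O | intermediate
24 | lithium enolate of the methyl ketone of 23 | C=C(O[Li])[C@@H]1[C@@H](O[Si](C)(C)C(C)(C)C)CC(C)=CC(=O)[C@@]1(C)C=O | intermediate
25 | (1R,2S,5S,6S)-6-[(tert-butyldimethylsilyl)oxy]-2-hydroxy-11,12,13-trinordauc-8-ene-4,10-dione, trans-fused bicyclo[5.3.0]decene ketol | CC(C)(C)[Si](C)(C)O[C@H]1CC(C)=CC(=O)[C@@]2(C)[C@@H](O)CC(=O)[C@H]12 | intermediate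
26 | isopropylmagnesium chloride | CC(C)[Mg]Cl | starting material
27 | (1R,2S,4R,5S,6S)-6-[(tert-butyldimethylsilyl)oxy]-2,4-dihydroxydauc-8-en-10-one | CC(C)(C)[Si](C)(C)O[C@H]1CC(C)=CC(=O)[C@@]2(C)[C@@H](O)C[C@@](O)(C(C)C)[C@H]12 | intermediate
28 | (1R,2S,4R,5S,6S)-2-acetoxy-6-[(tert-butyldimethylsilyl)oxy]-4-hydroxydauc-8-en-10-one | CC(C)(C)[Si](C)(C)O[C@H]1CC(C)=CC(=O)[C@@]2(C)[C@@H](OC(C)=O)C[C@@](O)(C(C)C)[C@H]12 | intermediate
29 | (1S,2S,4R,5S,6S,10S)-2-acetoxy-6-[(tert-butyldimethylsilyl)oxy]dauc-8-ene-4,10-diol | CC(C)(C)[Si](C)(C)O[C@H]1CC(C)=C[C@H](O)[C@@]2(C)[C@@H](OC(C)=O)C[C@@](O)(C(C)C)[C@H]12 | intermediate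
30 | (1R,2S,4R,5S,6S,10S)-2-acetoxy-10-benzoyloxy-6-[(tert-butyldimethylsilyl)oxy]dauc-8-en-4-ol | CC(C)(C)[Si](C)(C)O[C@H]1CC(C)=C[C@H](OC(=O)c3ccccc3)[C@@]2(C)[C@@H](OC(C)=O)C[C@@](O)(C(C)C)[C@H]12 | intermediate
31 | (1R,2S,4R,5S,6S,10S)-2-acetoxy-10-benzoyloxydauc-8-ene-4,6-diol | O[C@H]1CC(C)=C[C@H](OC(=O)c3ccccc3)[C@@]2(C)[C@@H](OC(C)=O)C[C@@](O)(C(C)C)[C@H]12 | intermediate
32 | angelic acid, (Z)-2-methylbut-2-enoic acid | C/C=C(/C)C(=O)O | starting material
33 | angelic 2,4,6-trichlorobenzoic anhydride | C/C=C(/C)C(=O)OC(=O)c1c(Cl)cc(Cl)cc1Cl | intermediate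
34 | (1R,2S,4R,5S,6S,10S)-2-acetoxy-6-angeloyloxy-10-benzoyloxydauc-8-en-4-ol (CNP0248576.1) | C/C=C(/C)C(=O)O[C@H]1CC(C)=C[C@H](OC(=O)c2ccccc2)[C@@]2(C)[C@@H](OC(C)=O)C[C@@](O)(C(C)C)[C@H]12 | target

Total step count: 18. Longest linear sequence: 18 steps, from 1 to 34.

Steps most likely to fail

Step 9. The conjugate addition may be slow on the α-methylated enone arm or lose selectivity (attack at the methyl-bearing C8 terminus or syn to the silyloxy group). Silanol may be eliminated from the γ-position, which leads toward a tropone, and the copper-bound enolate may be protonated instead of captured by formaldehyde. The fallback separates the two bond formations and sets out from 15. Cuprate 19 is added in the presence of Me3SiCl, which accelerates 1,4-addition and takes the enolate out of the basic medium, to give the isolable trimethylsilyl enol ether F1. MeLi in THF then regenerates the copper-free lithium enolate 20 from it, and gaseous formaldehyde is added at −78 °C (regenerated-enolate aldol). The route is rejoined at 21.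

Step 13. The secondary alkyl metal may enolise the cyclopentanone or reduce it by β-hydride transfer instead of adding, and prolonged exposure may bring attack at C10. The fallback changes the nucleophile to one that cannot deliver hydride and sets out from 25. Isopropenylmagnesium bromide 13 with LaCl3·2LiCl adds to C4 to give the isopropenyl carbinol F2. The 1,1-disubstituted alkene of this carbinol is then hydrogenated selectively with RhCl(PPh3)3 under H2 in benzene, leaving the hindered C8=C9 enone untouched. The route is rejoined at 27.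

Step 12. The β-keto aldehyde may lose its formyl group by retro-Claisen cleavage, the lithium aldolate may reopen by retro-aldol reaction, or the enolate may attack the aldehyde face that puts the hydroxyl cis to C15. The fallback avoids strong base and sets out from 21. Parikh–Doering oxidation (SO3·pyridine, DMSO, iPr2NEt) converts the primary alcohol into the enol-ether aldehyde F3 without touching the enol ether. MgBr2·OEt2 in CH2Cl2 at −78 °C then chelates the 1,3-keto aldehyde and triggers a Mukaiyama-type (Prins) addition of the enol ether terminus C3 to C2. Aqueous work-up hydrolyses the oxocarbenium ion with loss of ethanol, and the route is rejoined at 25.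

Further compounds
F1 | step 9 | trimethylsilyl enol ether of the C5 adduct, (5S,6S)-configured, C10–OSiMe3 and C10=C1 | C=C(OCC)[C@@H]1[C@@H](O[Si](C)(C)C(C)(C)C)CC(C)=CC(O[Si](C)(C)C)=C1C
F2 | step 13 | (1R,2S,4S,5S,6S)-6-[(tert-butyldimethylsilyl)oxy]-2,4-dihydroxydauca-8,11-dien-10-one | CC(C)(C)[Si](C)(C)O[C@H]1CC(C)=CC(=O)[C@@]2(C)[C@@H](O)C[C@@](O)(C(C)=C)[C@H]12
F3 | step 12 | (1R,6S,7S)-6-[(tert-butyldimethylsilyl)oxy]-7-(1-ethoxyethenyl)-1,4-dimethyl-2-oxocyclohept-3-ene-1-carbaldehyde | C=C(OCC)[C@@H]1[C@@H](O[Si](C)(C)C(C)(C)C)CC(C)=CC(=O)[C@@]1(C)C=O
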